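**Retrosynthetic overview**

1. The tertiary carbinol C4 with its CH2OH (C15) is read as a dihydroxylated exocyclic methylene. C4 therefore stays sp2 and oxygen-free until the last step (osmylation anti to the C5 acetate), and the northern diol is never protected.
2. The ten-membered carbocycle is closed at C4–C5 by CrCl2/NiCl2-mediated (Nozaki–Hiyama–Kishi) addition of a C4 alkenyl triflate to the C5 aldehyde. The enabling feature is that C4 is the exocyclic carbon on C3 of the flat 3(2H)-furanone ring (ring O, C3, C2, C1, C10): this ring holds C3 and quaternary C10 in a fixed 1,3-relationship, and C4 can be sp2 without touching any stereocentre.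
3. The seco aldehyde comes from a zinc Barbier union (C7–C8) of a furanone aldehyde with a glyceraldehyde-derived 2-(bromomethyl)acrylate, then methacrylation at O-8 and lactone closure (O on C6 to C12).
4. The furanone comes from (R)-lactic acid: its pivalaldehyde acetal (a temporary ring) sets quaternary C10 by alkylation and then acylates an alkynyllithium; cycloisomerisation, oxidation and enol triflate formation follow.
5. Order of ring formation: furanone (step 4), lactone (step 12), ten-membered carbocycle (step 14).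

Key step: step 14

Remark: locants C1–C15 follow the germacrane numbering of the target (C1 ketone, C2=C3, ring oxygen between C3 and C10, C6 lactone carbon, C8 ester carbon, C11=C13, C12 lactone carbonyl, C14 methyl, C15 CH2OH); (R)-lactic acid, (R)-glyceraldehyde acetonide and racemic but-3-yn-2-ol are assumed to be purchased.

**Route**

Step 1
Reactants: 1 (R)-lactic acid; 2 pivalaldehyde
Product: 3 (2R,5R)-2-tert-butyl-5-methyl-1,3-dioxolan-4-one
Conditions: p-TsOH·H2O (cat.), H2SO4 (cat.), pentane, reflux, Dean–Stark trap; crystallisation from pentane at −78 °C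
Reagents that add atoms: none
Why: Acid-catalysed acetalisation of an α-hydroxy acid under thermodynamic control should give mainly the cis acetal (tert-butyl and methyl on one face), purified by crystallisation, so that the acetal carbon stores the configuration of the lactic acid centre for step 2.

Step 2
Reactants: 3 (2R,5R)-2-tert-butyl-5-methyl-1,3-dioxolan-4-one; 4 allyl bromide
Product: 6 (2R,5S)-5-allyl-2-tert-butyl-5-methyl-1,3-dioxolan-4-one, via lithium enolate 5 (not isolated)
Conditions: LiN(iPr)2, THF, −78 °C; then 4, −78 → −20 °C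
Reagents that add atoms: none
Why: Enolate alkylation in the sense of self-regeneration of stereocentres: the planar enolate 5 is attacked on the face opposite to tert-butyl, so allyl takes the place of the former hydrogen and the quaternary centre that becomes C10 is set (S).

Step 3
Reactants: 6 (2R,5S)-5-allyl-2-tert-butyl-5-methyl-1,3-dioxolan-4-one; 7 (±)-but-3-yn-2-ol
Product: 10 (6S)-2,6-dihydroxy-6-methylnon-8-en-3-yn-5-one, via dilithiated butynol 8 (not isolated), via cyclic lithium hemiketal 9 (not isolated)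
Conditions: 7, n-BuLi (2.1 equiv), THF, −78 → 0 °C; then 6, −78 → −30 °C; then H2O
Reagents that add atoms: none
Why: Acylation of an alkynyllithium by the lactone-type carbonyl of the dioxolanone: adduct 9 should persist as a cyclic lithium hemiketal until work-up, which prevents a second addition, and its hydrolysis releases pivalaldehyde and the tertiary hydroxyl at C10 without touching that centre (the propargylic carbinol is a mixture that is erased in step 5).

Step 4
Reactants: 10 (6S)-2,6-dihydroxy-6-methylnon-8-en-3-yn-5-one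
Product: 11 (2S)-2-allyl-5-(1-hydroxyethyl)-2-methylfuran-3(2H)-one
Conditions: (p-CF3C6H4)3PAuCl (5 mol %), AgOTf (5 mol %), toluene, rt
Reagents that add atoms: none
Why: 5-endo-dig cycloisomerisation of a γ-hydroxy ynone to a 3(2H)-furanone: the tertiary hydroxyl adds to the gold-activated alkyne carbon that becomes C3, whereas the secondary propargylic hydroxyl cannot reach the alkyne, and no stereocentre is involved.

Step 5
Reactants: 11 (2S)-2-allyl-5-(1-hydroxyethyl)-2-methylfuran-3(2H)-one
Product: 12 (2S)-5-acetyl-2-allyl-2-methylfuran-3(2H)-one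
Conditions: Dess–Martin periodinane, NaHCO3, CH2Cl2, 0 °C → rt
Reagents that add atoms: none
Why: Dess–Martin oxidation of a secondary alcohol, in which both carbinol epimers converge on the methyl ketone whose carbonyl carbon is C4.

Step 6
Reactants: 12 (2S)-5-acetyl-2-allyl-2-methylfuran-3(2H)-one
Product: 14 1-[(5S)-5-allyl-5-methyl-4-oxo-4,5-dihydrofuran-2-yl]vinyl trifluoromethanesulfonate, via potassium enolate 13 (not isolated)
Conditions: KN(SiMe3)2, THF, −78 °C; then PhNTf2, −78 → 0 °C
Reagents that add atoms: N-phenylbis(trifluoromethanesulfonimide), O=S(=O)(N(c1ccccc1)S(=O)(=O)C(F)(F)F)C(F)(F)F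
Why: Enol triflate formation from a methyl ketone: the acetyl methyl group is the only enolisable position of 12, because C10 is quaternary and H-2 is vinylic, so a single enolate and a single 1-substituted vinyl triflate should form.

Step 7
Reactants: 14 1-[(5S)-5-allyl-5-methyl-4-oxo-4,5-dihydrofuran-2-yl]vinyl trifluoromethanesulfonate
Product: 15 1-[(5S)-5-methyl-4-oxo-5-(2-oxoethyl)-4,5-dihydrofuran-2-yl]vinyl trifluoromethanesulfonate
Conditions: OsO4 (2 mol %), NaIO4 (4 equiv), 2,6-lutidine, dioxane/H2O (3:1), rt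
Reagents that add atoms: osmium tetroxide, O=[Os](=O)(=O)=O (catalytic); sodium periodate, [Na+].[O-]I(=O)(=O)=O
Why: Lemieux–Johnson oxidative cleavage: the monosubstituted allyl double bond is dihydroxylated much faster than the electron-poor triflate-bearing and furanone double bonds, and NaIO4 cleaves the diol to the C8 aldehyde, which is used without delay because the furanone oxygen is a β-leaving group.

Step 8
Reactants: 16 (R)-2,2-dimethyl-1,3-dioxolane-4-carbaldehyde; 17 methyl acrylate
Product: 18 methyl 2-{[(4R)-2,2-dimethyl-1,3-dioxolan-4-yl](hydroxy)methyl}prop-2-enoate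
Conditions: DABCO (0.3 equiv), dioxane/H2O (1:1), rt
Reagents that add atoms: none
Why: Morita–Baylis–Hillman reaction, whose new carbinol centre forms as a mixture that is erased in step 9, while the dioxolane centre (future C6) is carried through unchanged.

Step 9
Reactants: 18 methyl 2-{[(4R)-2,2-dimethyl-1,3-dioxolan-4-yl](hydroxy)methyl}prop-2-enoate
Product: 19 methyl (2Z)-2-(bromomethyl)-3-[(4S)-2,2-dimethyl-1,3-dioxolan-4-yl]prop-2-enoate
Conditions: N-bromosuccinimide, Me2S, CH2Cl2, 0 °C → rt
Reagents that add atoms: N-bromosuccinimide, O=C1CCC(=O)N1Br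
Why: Corey–Kim-type bromination with allylic transposition (SN2′): bromide displaces the alkoxysulfonium group at the terminal carbon, and both carbinol epimers converge on the thermodynamically preferred Z alkene, in which the ester is trans to the dioxolane.

Step 10
Reactants: 15 1-[(5S)-5-methyl-4-oxo-5-(2-oxoethyl)-4,5-dihydrofuran-2-yl]vinyl trifluoromethanesulfonate; 19 methyl (2Z)-2-(bromomethyl)-3-[(4S)-2,2-dimethyl-1,3-dioxolan-4-yl]prop-2-enoate
Product: 21 methyl (3R,4R)-3-[(4S)-2,2-dimethyl-1,3-dioxolan-4-yl]-4-hydroxy-2-methylidene-5-{(2S)-2-methyl-3-oxo-5-[1-(triflyloxy)vinyl]-2,3-dihydrofuran-2-yl}pentanoate, via allylzinc bromide 20 (not isolated)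
Conditions: Zn dust, THF/sat. aq. NH4Cl (2:1), 0 °C → rt
Reagents that add atoms: none
Why: Zinc-mediated Barbier allylation with a 2-(bromomethyl)acrylate: allylzinc 20 adds through its γ-carbon in a closed six-membered transition state in which the Z-disposed dioxolane leads to the 7,8-syn adduct, and allylic 1,3-strain keeps H-6 in the plane of the allyl unit so that the aldehyde approaches anti to the dioxolane C–O bond, which should set C7 (R) and C8 (R), while the vinylogous-ester ketone and the vinyl triflate are inert.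

Step 11
Reactants: 21 methyl (3R,4R)-3-[(4S)-2,2-dimethyl-1,3-dioxolan-4-yl]-4-hydroxy-2-methylidene-5-{(2S)-2-methyl-3-oxo-5-[1-(triflyloxy)vinyl]-2,3-dihydrofuran-2-yl}pentanoate
Product: 22 methyl (3R,4R)-3-[(4S)-2,2-dimethyl-1,3-dioxolan-4-yl]-4-(methacryloyloxy)-2-methylidene-5-{(2S)-2-methyl-3-oxo-5-[1-(triflyloxy)vinyl]-2,3-dihydrofuran-2-yl}pentanoate
Conditions: methacrylic anhydride, Et3N, DMAP (cat.), CH2Cl2, 0 °C → rt
Reagents that add atoms: methacrylic anhydride, C=C(C)C(=O)OC(=O)C(C)=C
Why: DMAP-catalysed acylation of the secondary alcohol, which installs the C8 ester of the target at once and removes the hydroxyl that could otherwise lactonise onto the methyl ester.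

Step 12
Reactants: 22 methyl (3R,4R)-3-[(4S)-2,2-dimethyl-1,3-dioxolan-4-yl]-4-(methacryloyloxy)-2-methylidene-5-{(2S)-2-methyl-3-oxo-5-[1-(triflyloxy)vinyl]-2,3-dihydrofuran-2-yl}pentanoate
Product: 24 (1R)-1-[(2S,3R)-2-(hydroxymethyl)-4-methylidene-5-oxooxolan-3-yl]-2-{(2S)-2-methyl-3-oxo-5-[1-(triflyloxy)vinyl]-2,3-dihydrofuran-2-yl}ethyl 2-methylprop-2-enoate, via diol ester 23 (not isolated)
Conditions: AcOH/H2O (4:1), 40 °C; then p-TsOH·H2O (cat.), CH2Cl2, rt
Reagents that add atoms: none
Why: Acetal hydrolysis followed by acid-catalysed lactonisation: the secondary C6 hydroxyl of 23 closes the five-membered lactone on the methyl ester in preference to the six-membered alternative from the primary hydroxyl, and the C6 and C7 substituents are trans as fixed in step 10.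

Step 13
Reactants: 24 (1R)-1-[(2S,3R)-2-(hydroxymethyl)-4-methylidene-5-oxooxolan-3-yl]-2-{(2S)-2-methyl-3-oxo-5-[1-(triflyloxy)vinyl]-2,3-dihydrofuran-2-yl}ethyl 2-methylprop-2-enoate
Product: 25 (1R)-1-[(2S,3R)-2-formyl-4-methylidene-5-oxooxolan-3-yl]-2-{(2S)-2-methyl-3-oxo-5-[1-(triflyloxy)vinyl]-2,3-dihydrofuran-2-yl}ethyl 2-methylprop-2-enoate
Conditions: Dess–Martin periodinane, NaHCO3, CH2Cl2, 0 °C → rt
Reagents that add atoms: none
Why: Dess–Martin oxidation of the primary alcohol under buffered, non-basic conditions, so that the α-acyloxy aldehyde is not epimerised at C6 and can be carried on crude.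

Step 14
Reactants: 25 (1R)-1-[(2S,3R)-2-formyl-4-methylidene-5-oxooxolan-3-yl]-2-{(2S)-2-methyl-3-oxo-5-[1-(triflyloxy)vinyl]-2,3-dihydrofuran-2-yl}ethyl 2-methylprop-2-enoate
Product: 27 (5R,6S,7R,8R,10S)-5-hydroxy-8-(methacryloyloxy)-1-oxo-3,10-epoxygermacra-2,4(15),11(13)-trien-12,6-olide, via alkenylchromium dichloride 26 (not isolated)
Conditions: CrCl2 (8 equiv), NiCl2 (0.2 equiv), degassed DMF, rt, syringe-pump addition of 25 (final 2 mM)
Reagents that add atoms: none
Why: Nozaki–Hiyama–Kishi reaction: zerovalent nickel, formed from NiCl2 by CrCl2, inserts into the C4–OTf bond, transmetalation to trivalent chromium gives alkenylchromium 26, and this adds to the C5 aldehyde; the closest known reaction type is the CrCl2/NiCl2-mediated alkenyl triflate–aldehyde macrocyclisation used to close strained nine- to eleven-membered carbocycles. It closes the ten-membered carbocycle C1–C10 (nine-membered when counted through the furanone oxygen) by exo 1,2-addition to the carbonyl, the chain ends being pre-oriented because the flat furanone holds C3 and quaternary C10 in a 1,3-relationship and C9 leaves this ring on one face only. The only new stereocentre, C5, is controlled by C6: non-chelated (polar) addition anti to the C6–O bond of the lactone gives the 5,6-anti alcohol, and this arrangement (O-6 anti to C4, C7 gauche) is also the one a ring bond C4–C5 requires, so substrate control and ring closure should be matched. The step needs chemoselectivity for the aldehyde over the furanone ketone, the methacrylate, the methylene lactone and the esters, which the low basicity and aldehyde selectivity of organochromium reagents secure, and ring closure over oligomerisation, which slow addition to about 2 mM secures. Since C4 is sp2 and oxygen-free here, the nucleophilic terminus carries no stereocentre, no protecting group and no β-leaving group.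

Step 15
Reactants: 27 (5R,6S,7R,8R,10S)-5-hydroxy-8-(methacryloyloxy)-1-oxo-3,10-epoxygermacra-2,4(15),11(13)-trien-12,6-olide
Product: 28 (5R,6S,7R,8R,10S)-5-acetoxy-8-(methacryloyloxy)-1-oxo-3,10-epoxygermacra-2,4(15),11(13)-trien-12,6-olide
Conditions: Ac2O, pyridine, DMAP (cat.), CH2Cl2, 0 °C → rt
Reagents that add atoms: acetic anhydride, CC(=O)OC(C)=O
Why: Acetylation of the only free hydroxyl group, done before the osmylation because the acetate turns the allylic oxygen from a hydrogen-bond-directing into a shielding group.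

Step 16
Reactants: 28 (5R,6S,7R,8R,10S)-5-acetoxy-8-(methacryloyloxy)-1-oxo-3,10-epoxygermacra-2,4(15),11(13)-trien-12,6-olide
Product: 29 (4R,5S,6S,7R,8R,10S)-5-acetoxy-4,15-dihydroxy-8-(methacryloyloxy)-1-oxo-3,10-epoxygermacra-2,11(13)-dien-12,6-olide (CNP0275292.1)
Conditions: OsO4 (5 mol %), N-methylmorpholine N-oxide (1.1 equiv), acetone/H2O (5:1), 0 °C
Reagents that add atoms: osmium tetroxide, O=[Os](=O)(=O)=O (catalytic); N-methylmorpholine N-oxide, C[N+]1([O-])CCOCC1
Why: Catalytic syn-dihydroxylation: the 4(15)-methylene is not attached to a carbonyl carbon and is twisted out of the furanone plane, so it should react faster with electrophilic OsO4 than the two α,β-unsaturated ester alkenes and the furanone enone, and because the ring forces C6 to lie syn to C3 the C5–OAc bond stands on one face of this alkene, so that OsO4 adds to the other face (anti to the allylic oxygen, the usual sense for allylic esters), which sets C4 (R) and delivers both hydroxyl groups unprotected.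

**Compound list**

1 | (R)-lactic acid | C[C@@H](O)C(=O)O | starting material
2 | pivalaldehyde | CC(C)(C)C=O | starting material
3 | (2R,5R)-2-tert-butyl-5-methyl-1,3-dioxolan-4-one (cis) | C[C@H]1O[C@@H](C(C)(C)C)OC1=O | intermediate
4 | allyl bromide | C=CCBr | starting material
5 | lithium enolate of 3, lithium (2R)-2-tert-butyl-5-methyl-1,3-dioxol-4-olate | CC1=C(O[Li])O[C@H](C(C)(C)C)O1 | intermediate
6 | (2R,5S)-5-allyl-2-tert-butyl-5-methyl-1,3-dioxolan-4-one | C=CC[C@]1(C)O[C@@H](C(C)(C)C)OC1=O | intermediate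
7 | (±)-but-3-yn-2-ol | C#CC(C)O | starting material
8 | dilithiated but-3-yn-2-ol (lithium 4-lithiobut-3-yn-2-olate) | [Li]C#CC(C)O[Li] | intermediate
9 | cyclic lithium hemiketal from 8 and 6 (mixture at the two new centres) | C=CC[C@]1(C)O[C@@H](C(C)(C)C)OC1(O[Li])C#CC(C)O[Li] | intermediate
10 | (6S)-2,6-dihydroxy-6-methylnon-8-en-3-yn-5-one (both C2 epimers) | C=CC[C@](C)(O)C(=O)C#CC(C)O | intermediate
11 | (2S)-2-allyl-5-(1-hydroxyethyl)-2-methylfuran-3(2H)-one (both carbinol epimers) | C=CC[C@]1(C)OC(=CC1=O)C(C)O | intermediate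
12 | (2S)-5-acetyl-2-allyl-2-methylfuran-3(2H)-one | C=CC[C@]1(C)OC(=CC1=O)C(C)=O | intermediate
13 | potassium enolate of 12 | C=CC[C@]1(C)OC(=CC1=O)C(=C)O[K] | intermediate
14 | 1-[(5S)-5-allyl-5-methyl-4-oxo-4,5-dihydrofuran-2-yl]vinyl trifluoromethanesulfonate | C=CC[C@]1(C)OC(=CC1=O)C(=C)OS(=O)(=O)C(F)(F)F | intermediate
15 | 1-[(5S)-5-methyl-4-oxo-5-(2-oxoethyl)-4,5-dihydrofuran-2-yl]vinyl trifluoromethanesulfonate | O=CC[C@]1(C)OC(=CC1=O)C(=C)OS(=O)(=O)C(F)(F)F | intermediate
16 | (R)-2,2-dimethyl-1,3-dioxolane-4-carbaldehyde | O=C[C@H]1COC(C)(C)O1 | starting material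
17 | methyl acrylate | C=CC(=O)OC | starting material
18 | methyl 2-{[(4R)-2,2-dimethyl-1,3-dioxolan-4-yl](hydroxy)methyl}prop-2-enoate (both carbinol epimers) | C=C(C(=O)OC)C(O)[C@H]1COC(C)(C)O1 | intermediate
19 | methyl (2Z)-2-(bromomethyl)-3-[(4S)-2,2-dimethyl-1,3-dioxolan-4-yl]prop-2-enoate | BrC/C(C(=O)OC)=C\[C@H]1COC(C)(C)O1 | intermediate
20 | allylzinc bromide from 19 | Br[Zn]C/C(C(=O)OC)=C\[C@H]1COC(C)(C)O1 | intermediate
21 | methyl (3R,4R)-3-[(4S)-2,2-dimethyl-1,3-dioxolan-4-yl]-4-hydroxy-2-methylidene-5-{(2S)-2-methyl-3-oxo-5-[1-(triflyloxy)vinyl]-2,3-dihydrofuran-2-yl}pentanoate (6S,7R,8R,10S in target numbering) | O[C@H](C[C@]1(C)OC(=CC1=O)C(=C)OS(=O)(=O)C(F)(F)F)[C@@H](C(=C)C(=O)OC)[C@H]1COC(C)(C)O1 | intermediate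
22 | methyl (3R,4R)-3-[(4S)-2,2-dimethyl-1,3-dioxolan-4-yl]-4-(methacryloyloxy)-2-methylidene-5-{(2S)-2-methyl-3-oxo-5-[1-(triflyloxy)vinyl]-2,3-dihydrofuran-2-yl}pentanoate | C=C(C)C(=O)O[C@H](C[C@]1(C)OC(=CC1=O)C(=C)OS(=O)(=O)C(F)(F)F)[C@@H](C(=C)C(=O)OC)[C@H]1COC(C)(C)O1 | intermediate
23 | methyl (3S,4R)-3-[(1S)-1,2-dihydroxyethyl]-4-(methacryloyloxy)-2-methylidene-5-{(2S)-2-methyl-3-oxo-5-[1-(triflyloxy)vinyl]-2,3-dihydrofuran-2-yl}pentanoate | C=C(C)C(=O)O[C@H](C[C@]1(C)OC(=CC1=O)C(=C)OS(=O)(=O)C(F)(F)F)[C@@H](C(=C)C(=O)OC)[C@H](O)CO | intermediate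
24 | (1R)-1-[(2S,3R)-2-(hydroxymethyl)-4-methylidene-5-oxooxolan-3-yl]-2-{(2S)-2-methyl-3-oxo-5-[1-(triflyloxy)vinyl]-2,3-dihydrofuran-2-yl}ethyl 2-methylprop-2-enoate | C=C(C)C(=O)O[C@H](C[C@]1(C)OC(=CC1=O)C(=C)OS(=O)(=O)C(F)(F)F)[C@H]1C(=C)C(=O)O[C@@H]1CO | intermediate
25 | (1R)-1-[(2S,3R)-2-formyl-4-methylidene-5-oxooxolan-3-yl]-2-{(2S)-2-methyl-3-oxo-5-[1-(triflyloxy)vinyl]-2,3-dihydrofuran-2-yl}ethyl 2-methylprop-2-enoate | C=C(C)C(=O)O[C@H](C[C@]1(C)OC(=CC1=O)C(=C)OS(=O)(=O)C(F)(F)F)[C@H]1C(=C)C(=O)O[C@@H]1C=O | intermediate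
26 | alkenylchromium dichloride from 25 (CrCl2 in place of OTf at C4) | C=C(C)C(=O)O[C@H](C[C@]1(C)OC(=CC1=O)C(=C)[Cr](Cl)Cl)[C@H]1C(=C)C(=O)O[C@@H]1C=O | intermediate
27 | (5R,6S,7R,8R,10S)-5-hydroxy-8-(methacryloyloxy)-1-oxo-3,10-epoxygermacra-2,4(15),11(13)-trien-12,6-olide | C=C(C)C(=O)O[C@@H]1C[C@]2(C)OC(=CC2=O)C(=C)[C@@H](O)[C@H]2OC(=O)C(=C)[C@@H]21 | intermediate
28 | (5R,6S,7R,8R,10S)-5-acetoxy-8-(methacryloyloxy)-1-oxo-3,10-epoxygermacra-2,4(15),11(13)-trien-12,6-olide | C=C(C)C(=O)O[C@@H]1C[C@]2(C)OC(=CC2=O)C(=C)[C@@H](OC(C)=O)[C@H]2OC(=O)C(=C)[C@@H]21 | intermediate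
29 | (4R,5S,6S,7R,8R,10S)-5-acetoxy-4,15-dihydroxy-8-(methacryloyloxy)-1-oxo-3,10-epoxygermacra-2,11(13)-dien-12,6-olide (CNP0275292.1) | C=C(C)C(=O)O[C@@H]1C[C@]2(C)OC(=CC2=O)[C@@](O)(CO)[C@@H](OC(C)=O)[C@H]2OC(=O)C(=C)[C@@H]21 | target

**Step count and risks**

Total step count: 16. Longest linear sequence: 14 steps (1–7, then 10–16).

Most likely to fail, with fallbacks:

1. Step 14 (ring closure). Intermolecular coupling to oligomers may outrun the strained closure, or facial control at the aldehyde may be lost, because the trans-fused lactone holds the C5–C8 segment stiff. The fallback reverses the ring order (carbocycle before lactone); it sets out from 22 and returns at 28. The acetonide of 22 is hydrolysed as in step 12 but without the acid-catalysed lactonisation, and the crude diol ester is silylated (Et3SiOTf, 2,6-lutidine, CH2Cl2, −78 °C) to methyl (3R,4R)-3-[(1S)-1,2-bis(triethylsilyloxy)ethyl]-4-(methacryloyloxy)-2-methylidene-5-{(2S)-2-methyl-3-oxo-5-[1-(triflyloxy)vinyl]-2,3-dihydrofuran-2-yl}pentanoate F1. Swern oxidation ((COCl)2, DMSO, then Et3N, −78 → −30 °C) converts the primary silyl ether directly into the α-silyloxy aldehyde F2. CrCl2/NiCl2 under the conditions of step 14 should then close the ten-membered ring on this more flexible open-chain substrate (non-chelated addition anti to the C6–OSiEt3 bond) to the macrocyclic hydroxy ester F3, and acetylation as in step 15 gives the acetate F4. HF·pyridine (THF, 0 °C) followed by p-TsOH (cat., CH2Cl2) removes the C6 silyl ether and closes the lactone, which gives 28.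

2. Step 16 (osmylation). The methacrylate and methylene-lactone double bonds may be oxidised in competition, or face selection at the 4(15)-alkene may be incomplete. The fallback replaces osmylation by epoxidation and enzymatic hydrolysis; it sets out from 28 and returns at 29. Dimethyldioxirane (acetone, −20 °C), a more strongly electrophilic oxidant that discriminates more sharply against the conjugated alkenes, should epoxidise the 4(15)-alkene on the face anti to the acetate and give the spiro-epoxide (4R,5S,6S,7R,8R,10S)-5-acetoxy-4,15-epoxy-8-(methacryloyloxy)-1-oxo-3,10-epoxygermacra-2,11(13)-dien-12,6-olide F5. An epoxide hydrolase (phosphate buffer pH 7.5, DMSO cosolvent, 30 °C) then adds water at the unsubstituted C15 with retention at C4 and gives 29; the neutral enzymatic opening is chosen because acid would bring in the neighbouring acetate and attack at C4.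

3. Step 10 (Barbier union). E/Z equilibration of the allylzinc may erode the syn selectivity, the dioxolane may give only a weak facial bias, and aldehyde 15 may be lost by β-elimination of the furanone oxygen. The fallback uses a cyclic allyl donor (ring control in place of acyclic control); it sets out from 18 (and 15) and returns at 24. Aqueous CF3CO2H converts 18, by acetal hydrolysis and lactonisation, into (5R)-4-hydroxy-5-(hydroxymethyl)-3-methylideneoxolan-2-one F6, whose primary hydroxyl is silylated (t-BuMe2SiCl, imidazole, DMF) to (5R)-5-{[(tert-butyldimethylsilyl)oxy]methyl}-4-hydroxy-3-methylideneoxolan-2-one F7. N-Bromosuccinimide/Me2S gives, with allylic transposition, (5S)-3-(bromomethyl)-5-{[(tert-butyldimethylsilyl)oxy]methyl}furan-2(5H)-one F8. Zinc-mediated Barbier reaction of F8 with 15 (THF/aq. NH4Cl) should add the γ-carbon anti to the ring substituent, which fixes the 6,7-trans lactone directly, and the E-locked allylzinc should give the C8-epimeric alcohol (1S)-1-[(2S,3R)-2-{[(tert-butyldimethylsilyl)oxy]methyl}-4-methylidene-5-oxooxolan-3-yl]-2-{(2S)-2-methyl-3-oxo-5-[1-(triflyloxy)vinyl]-2,3-dihydrofuran-2-yl}ethanol F9. Mitsunobu esterification with methacrylic acid (PPh3, diisopropyl azodicarboxylate, THF) inverts C8 and gives the silyl ether of 24, (1R)-1-[(2S,3R)-2-{[(tert-butyldimethylsilyl)oxy]methyl}-4-methylidene-5-oxooxolan-3-yl]-2-{(2S)-2-methyl-3-oxo-5-[1-(triflyloxy)vinyl]-2,3-dihydrofuran-2-yl}ethyl 2-methylprop-2-enoate F10; HF·pyridine (THF, 0 °C) then gives 24.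

**Further compounds**

F1 | step 14 | methyl (3R,4R)-3-[(1S)-1,2-bis(triethylsilyloxy)ethyl]-4-(methacryloyloxy)-2-methylidene-5-{(2S)-2-methyl-3-oxo-5-[1-(triflyloxy)vinyl]-2,3-dihydrofuran-2-yl}pentanoate | C=C(C)C(=O)O[C@H](C[C@]1(C)OC(=CC1=O)C(=C)OS(=O)(=O)C(F)(F)F)[C@@H](C(=C)C(=O)OC)[C@H](O[Si](CC)(CC)CC)CO[Si](CC)(CC)CC
F2 | step 14 | methyl (3R,4R)-4-(methacryloyloxy)-2-methylidene-3-[(1S)-2-oxo-1-(triethylsilyloxy)ethyl]-5-{(2S)-2-methyl-3-oxo-5-[1-(triflyloxy)vinyl]-2,3-dihydrofuran-2-yl}pentanoate | C=C(C)C(=O)O[C@H](C[C@]1(C)OC(=CC1=O)C(=C)OS(=O)(=O)C(F)(F)F)[C@@H](C(=C)C(=O)OC)[C@H](O[Si](CC)(CC)CC)C=O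
F3 | step 14 | methyl (5R,6S,7R,8R,10S)-5-hydroxy-8-(methacryloyloxy)-1-oxo-6-(triethylsilyloxy)-3,10-epoxygermacra-2,4(15),11(13)-trien-12-oate | C=C(C)C(=O)O[C@@H]1C[C@]2(C)OC(=CC2=O)C(=C)[C@@H](O)[C@@H](O[Si](CC)(CC)CC)[C@@H]1C(=C)C(=O)OC
F4 | step 14 | methyl (5R,6S,7R,8R,10S)-5-acetoxy-8-(methacryloyloxy)-1-oxo-6-(triethylsilyloxy)-3,10-epoxygermacra-2,4(15),11(13)-trien-12-oate | C=C(C)C(=O)O[C@@H]1C[C@]2(C)OC(=CC2=O)C(=C)[C@@H](OC(C)=O)[C@@H](O[Si](CC)(CC)CC)[C@@H]1C(=C)C(=O)OC
F5 | step 16 | (4R,5S,6S,7R,8R,10S)-5-acetoxy-4,15-epoxy-8-(methacryloyloxy)-1-oxo-3,10-epoxygermacra-2,11(13)-dien-12,6-olide | C=C(C)C(=O)O[C@@H]1C[C@]2(C)OC(=CC2=O)[C@@]3(CO3)[C@@H](OC(C)=O)[C@H]2OC(=O)C(=C)[C@@H]21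
F6 | step 10 | (5R)-4-hydroxy-5-(hydroxymethyl)-3-methylideneoxolan-2-one (both C4 epimers) | C=C1C(O)[C@@H](CO)OC1=O
F7 | step 10 | (5R)-5-{[(tert-butyldimethylsilyl)oxy]methyl}-4-hydroxy-3-methylideneoxolan-2-one (both C4 epimers) | C=C1C(O)[C@@H](CO[Si](C)(C)C(C)(C)C)OC1=O
F8 | step 10 | (5S)-3-(bromomethyl)-5-{[(tert-butyldimethylsilyl)oxy]methyl}furan-2(5H)-one | BrCC1=C[C@@H](CO[Si](C)(C)C(C)(C)C)OC1=O
F9 | step 10 | (1S)-1-[(2S,3R)-2-{[(tert-butyldimethylsilyl)oxy]methyl}-4-methylidene-5-oxooxolan-3-yl]-2-{(2S)-2-methyl-3-oxo-5-[1-(triflyloxy)vinyl]-2,3-dihydrofuran-2-yl}ethanol | O[C@@H](C[C@]1(C)OC(=CC1=O)C(=C)OS(=O)(=O)C(F)(F)F)[C@H]1C(=C)C(=O)O[C@@H]1CO[Si](C)(C)C(C)(C)C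
F10 | step 10 | (1R)-1-[(2S,3R)-2-{[(tert-butyldimethylsilyl)oxy]methyl}-4-methylidene-5-oxooxolan-3-yl]-2-{(2S)-2-methyl-3-oxo-5-[1-(triflyloxy)vinyl]-2,3-dihydrofuran-2-yl}ethyl 2-methylprop-2-enoate | C=C(C)C(=O)O[C@H](C[C@]1(C)OC(=CC1=O)C(=C)OS(=O)(=O)C(F)(F)F)[C@H]1C(=C)C(=O)O[C@@H]1CO[Si](C)(C)C(C)(C)C
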